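**Two runs.** Sunday's run and Wednesday's run carry the argument; the question is how far free monomer falls in the flask.

| flask | free monomer | initiator | remark | time |
|---|---|---|---|---|
| Monday's | 14 mM | 0.4 mol% | run made earlier |  |
| Sunday's | 22 mM | 0.4 mol% | run made earlier |  |
| Wednesday's | 10 mM | 0.6 mol% | run made earlier |  |
| flask | 10 mM | 0.4 mol% |  | 10 min |

| run | time / min | isomer of the product / % | monomer in chains / % |
|---|---|---|---|
| Monday's | 2.50 | 12.2 | 13.5 |
| Monday's | 3.00 | 13.7 | 14.7 |
| Monday's | 4.00 | 17.9 | 19.1 |
| Monday's | 5.00 | 20.6 | 22.9 |
| Monday's | 6.00 | 22.7 | 22.6 |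
| Sunday's | 2.50 | 18.7 | 23.4 |
| Sunday's | 3.00 | 23.4 | 24.8 |
| Sunday's | 4.00 | 28.4 | 28.3 |
| Sunday's | 5.00 | 32.4 | 32.8 |
| Sunday's | 6.00 | 35.1 | 35.5 |
| Wednesday's | 2.50 | 7.7 | 11.7 |
| Wednesday's | 3.00 | 11.1 | 13.0 |
| Wednesday's | 4.00 | 13.3 | 14.0 |
| Wednesday's | 5.00 | 17.2 | 15.9 |
| Wednesday's | 6.00 | 18.4 | 19.2 |

(standard deviation of a reading: 1 percentage point)

1. the moment within 10 min at which there is most isomer of the product
2. the amount of isomer of the product, in percent of the free monomer charged, at that time

- the earlier runs were read with a standard deviation of 1 percentage point
- on the list of suspects stand: monomer in chains <-> isomer of the product; free monomer + living end -> monomer in chains + living end; free monomer + initiator -> living end + monomer in chains; monomer in chains + living end -> free monomer + living end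

**A floor.** Suppose each initiator has become one living end by 2.50 min, and that living ends both take up free monomer and, at a steady rate, return it from chains. Then the loss per living end is a straight line in c(free monomer). Sunday's run loses 20.4 min⁻¹ at a mean of 9.60 mM. Wednesday's run loses 8.67 min⁻¹ at 7.15 mM. The line reaches zero at the floor c*, the c(free monomer) where net loss stops (the equilibrium monomer concentration), read as 5.33 mM.

**First number.** The same line gives the flask a pseudo-first-order constant of 0.191 min⁻¹ for closing its gap to c*. So c(free monomer) reaches 6.03 mM at 10 min, still above the floor, and you put the peak at the end. Isomer took 49.6% of the converted monomer in the last readings, giving 19.7%.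

**Weak link.** Living ends are not there at time zero. Put c* back into Wednesday's run, also charged at 10 mM: its first reading implies a lag of 0.622 min. Going round once more gives 19.3%.

**The forecast.** It says 23.5% at 10 min, 4.2 percentage points above your figure. Its time rests on the ground that “Isomer simply tracks chains, and chains are still rising, so the maximum should fall at the end”. Its amount comes from scaling Wednesday's run to about 47% conversion at 10 min, where your figure stands on 38.9%.

**The flask.** It gives 19.9% at 10.0 min, with 61% of its free monomer left.

    monomer in chains ⇌ isomer of the product (K = 1.05, k = 0.0289 s⁻¹)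
    free monomer + living end → monomer in chains + living end, rate k2*[living end]*[free monomer] (k = 69.8 L mol⁻¹ s⁻¹)
    free monomer + initiator → living end + monomer in chains (k = 3.16 L mol⁻¹ s⁻¹)
    monomer in chains + living end → free monomer + living end, rate k4*[living end] as long as [monomer in chains] is above zero (k = 0.354 s⁻¹)

At 100 min the flask holds 50.7% free monomer, where c* stands at 53.3% of the charge. The neighbour charged with 40 mM has a constant of 0.763 min⁻¹, so c* predicts 13.4% left at 10.0 min, and it holds 13%.

The data are calculated for substances that don't exist, noise included.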